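## The problem

The target 31 contains two bicyclo[3.2.1] units that share the C6–C13 bond. Rings A (C4, C5, C6, C7, C9) and B (C6, C7, C9, C10, C11, C13) form a bicyclooctanedione with the C7 carbonyl as one-carbon bridge. Rings C (C6, C13, C14, C15, C17, C18) and D (C6, C13, C26, C19, C18) form a benzo-fused bicyclooctene with C6 as one-carbon bridge. C6 is therefore a quaternary carbon common to all four rings, and the neighbouring C13 is a second quaternary carbon that carries the arene.

Of the five stereocentres, C9 and C18 are bridgeheads and follow from ring closure. The ones that must be controlled are C6 (absolute), C13 relative to C6 (arene anti to C5 across C6–C13) and C4. At C4 the isopropenyl group lies exo, anti to C10 across C4–C9. A concerted ene closure of ring A would deliver the other epimer, because its hydrogen transfer to C10 requires the isopropylidene carbon to sit over C10.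

C6 can direct C13, since an electrophile adding to a C11 enolate at C13 must choose between the face bearing the angular C5 substituent and the free face. C13 then fixes C18 through the two-atom arene tether. The free hydroquinone (air-sensitive), the 1,1-disubstituted and trisubstituted alkenes (acid, electrophiles) and the 1,4-dione of ring B limit the conditions, so the hydroquinone is unveiled last.

The enabling feature is that C26 and C19 are attached to C13, which is alpha to the C11 ketone, and to C18, which is 1,3 to C13 across C6 on ring C. A nucleophilic C13 and an electrophilic C18 are thus spanned by exactly one edge of a symmetric 3,6-dioxygenated benzyne.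

## Retrosynthesis

**Hydroquinone last (31 to 29).** The two phenols are carried as methyl ethers in 29. They are released by oxidative demethylation to quinone 30 and reduction in the work-up. No skeletal bond is cut. The forward step must spare two alkenes and two ketones, which an oxidant acting on the electron-rich arene does and a Lewis-acidic ether cleavage would not.

**Ring A (29 to 28).** The C4–C9 bond is cut.
- An ene closure from a prenyl group is set aside because it would give the C4 epimer.
- An enolate alkylation at C9 is set aside because C9 and C10 enolates cannot be told apart.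
- Chosen instead is the conjugate addition of an allylsilane (C4 as gamma carbon) to C9 of ene-dione 28. Loss of silicon forms the isopropenyl group directly, and the open transition state can place it exo.
- C7 must be a planar carbonyl at this point, so that nothing on the one-carbon bridge crowds the exo side of C4.
- 28 comes from allyl compound 26 and silane 27 by cross-metathesis. 26 comes from diketone 24 by dehydrogenation, which can only occur at C9–C10 because C6 and C13 are quaternary.

**Ring C methyl (24 to 21).** The C15–C16 bond is cut back to enol triflate 21 (cross-coupling gives 22; desilylation and oxidation give 24 via 23). The triflate fixes the alkene at C15=C17, which a ketone at C15 could not do reliably beside the C11 ketone.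

**Key disconnection (21 to 10 and 17).** C13–C26 and C18–C19 are cut together. This removes the arene and ring D and leaves bicyclic silyl enol ether 10 plus aryne precursor 17 (aryne 19). In the forward step the enolate carbon C13 adds to the aryne, the aryl anion adds 1,4 to the ring C enone at C18, and the resulting C15 enolate 20 is triflated in the same flask. Making one bond at a time with aryl halides would have to force a di-ortho-substituted aryl group onto a carbon flanked by two quaternary centres. Three choices harden the step:
- C6 carries allyl, not prenyl, because a prenyl group is a good ene partner for arynes. Allyl also becomes the allylsilane later.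
- C7 is an equatorial silyl ether, not a ketone. A C7 ketone would offer the aryl anion a second five-membered closure by 1,2-addition. A ketal would place an oxygen syn-axial to the incoming arene.
- The C15 enolate is triflated before it can equilibrate.

**Regiodefined enol ether (10 to 9).** Deprotonation of the corresponding ketone would remove the more acidic C14 hydrogens. The enol ether is therefore made by 1,4-hydrosilylation of ene-dione 9, in which hydride goes to C14 and silicon to O11. The regiochemistry is set by the mechanism.

**Oxidation pattern (9 to 4).** The C11 carbonyl is taken back to the allylic methylene of dienone 8. The C17=C18 alkene is taken back to enone 6 (via dienol ether 7). The C7 silyl ether is taken back through alcohol 5 to the known type of bicyclic enedione 4. All three are functional-group changes on an intact skeleton.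

**C6 (4 to 1 and 2).** The C13=C14 and C6–C18 bonds are cut by a Robinson annulation. Prochiral triketone 3, from dione 1 and enone 2, is desymmetrised by an amino-amide catalyst. This sets C6 in the second step of the route, from two commercial compounds.

**Aryne precursor (17 to 11).** The C–Si bond is cut. Carbamate-directed ortho-lithiation of 12 (from phenol 11) can only occur at the position between the carbamate and a methoxy group. This gives 15 (via 13 and 14) and then 17 (via 16).

## Roads not taken

**Alternative 1:** The arene is built last. Its bonds C19–C26, C20–C22 and C23–C24 are cut, leaving bis(alkynyl boronate) A1 (rings A–C complete, alkynes on C13 and C18) and ethyne A2. A rhodium- or cobalt-mediated cyclotrimerisation would give bis-boronate A3, and oxidation of the two carbon–boron bonds would give 31.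
- Merits: no phenol protecting groups, no oxidative end-game, no arene regiochemistry, and the key step creates no stereocentre.
- Weak points: A1 needs two alkynyl groups cis on quaternary C13 and on C18. That is the same stereochemical problem as in the chosen plan, solved one bond at a time with less reactive partners. Alkynyl boronates are fragile towards base. The metal must ignore two alkenes and two ketones.
- Comparison: Alternative 1 has the better final stage. The chosen plan sets against this that the arene arrives as one reagent and both ring-fusion bonds form in one step from a regiodefined enolate.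

**Alternative 2:** The C13–C14 bond is cut with dearomatisation. In mirror-symmetric fluorene A4, a chiral palladium catalyst would ionise the allylic carbonate, and one of the two enantiotopic phenol rings would attack through C13 to give dienone A5.
- Merits: the substrate is achiral and easily assembled. The catalyst sets C13 and C18 in the ring-forming step. The C15 methyl alkene is already present.
- Weak points: the nucleophilic carbon is the fully substituted biaryl carbon of the fluorene, and O-allylation competes. A5 lacks C4, C5 and the isopropenyl group. C6 is still sp2 and would have to become the quaternary centre late, at the most crowded position, before ring A can be closed.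
- Comparison: Alternative 2 is better on catalytic enantiocontrol and on the ring C alkene, which costs the chosen plan a triflation and a cross-coupling. The chosen plan makes C6 first, by a well-known annulation, and lets it direct C13.

**Alternative 3:** C6–C13 and C9–C10 are cut. Ionisation of tertiary chloride A6 would give a 2-siloxyallyl cation (C13–C11–C10) that adds across the tethered 5,5-dimethoxycyclopentadiene in a (4+3) cycloaddition to give pentacycle A7.
- Merits: this step forms more skeleton than the aryne step. It builds the bridged A/B unit with its C7 bridge and three stereocentres at once. The C4 acetyl group is epimerisable, so the exo isomer could be reached thermodynamically.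
- Weak points: A6 combines a tertiary benzylic alpha-chloro ketone derivative with a dimerisation-prone cyclopentadienone ketal on a benzo-fused seven-membered ring. Absolute control must be relayed from C18 through the tether. Afterwards the C4=C5 alkene must be reduced and the acetyl group methylenated beside two ring ketones.
- Comparison: Alternative 3 wins on bonds per step. The chosen plan has a far more accessible, enantioenriched precursor and a key step whose selectivity rests on one existing stereocentre.

Key step: step 11

Remark: atom numbers C1 to C26 follow the order of the target SMILES and are kept for all intermediates. The CIP descriptor of C6 changes along the route although its spatial arrangement does not.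

## Route

Step 1
Reactants: 1 2-allylcyclohexane-1,3-dione; 2 methyl vinyl ketone
Product: 3 2-allyl-2-(3-oxobutyl)cyclohexane-1,3-dione
Conditions: Et3N (cat.), neat, rt
Reagents that add atoms: none
Why: Michael addition of the acidic 1,3-dione to the enone is the first half of a Robinson annulation. The product is a prochiral triketone, so no stereocentre is formed.

Step 2
Reactants: 3 2-allyl-2-(3-oxobutyl)cyclohexane-1,3-dione
Product: 4 (R)-8a-allyl-3,4,8,8a-tetrahydronaphthalene-1,6(2H,7H)-dione
Conditions: (S)-N-[(Sa)-2'-(p-toluenesulfonamido)-1,1'-binaphthalen-2-yl]pyrrolidine-2-carboxamide (2 mol%), PhCO2H (1 mol%), neat, rt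
Reagents that add atoms: none
Why: Enamine-mediated intramolecular aldol condensation (Hajos–Parrish-type Robinson annulation) in which the (S)-prolinamide distinguishes the two enantiotopic ring carbonyls and so sets C6. The catalyst sense that leads to (S)-Wieland–Miescher ketone in the methyl series should give the same spatial arrangement here, which is named R because allyl outranks the ring methylene.

Step 3
Reactants: 4 (R)-8a-allyl-3,4,8,8a-tetrahydronaphthalene-1,6(2H,7H)-dione
Product: 5 (4aR,5S)-4a-allyl-5-hydroxy-4,4a,5,6,7,8-hexahydronaphthalen-2(3H)-one
Conditions: NaBH4 (0.3 equiv), EtOH, −10 °C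
Reagents that add atoms: none
Why: Chemoselective hydride reduction of the saturated C7 ketone in the presence of the enone, as is usual for this ring system. Hydride should enter anti to the axial angular allyl group, giving the equatorial C7 hydroxyl cis to allyl.

Step 4
Reactants: 5 (4aR,5S)-4a-allyl-5-hydroxy-4,4a,5,6,7,8-hexahydronaphthalen-2(3H)-one
Product: 6 (4aR,5S)-4a-allyl-5-(tert-butyldimethylsilyloxy)-4,4a,5,6,7,8-hexahydronaphthalen-2(3H)-one
Conditions: t-BuMe2SiCl, imidazole, DMF, 40 °C
Reagents that add atoms: tert-butyldimethylsilyl chloride CC(C)(C)[Si](C)(C)Cl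
Why: Standard silylation of a secondary alcohol. The ether should survive amide base, peroxide, copper hydride and CsF, and it leaves only hydrogen at C7 on the face that is arylated later.

Step 5
Reactants: 6 (4aR,5S)-4a-allyl-5-(tert-butyldimethylsilyloxy)-4,4a,5,6,7,8-hexahydronaphthalen-2(3H)-one
Product: 8 (4aS,5S)-4a-allyl-5-(tert-butyldimethylsilyloxy)-5,6,7,8-tetrahydronaphthalen-2(4aH)-one, via trimethylsilyl dienol ether 7 (not isolated)
Conditions: LiN(iPr)2, Me3SiCl, THF, −78 °C; then Pd(OAc)2, MeCN, rt
Reagents that add atoms: none
Why: Saegusa–Ito dehydrogenation. Kinetic deprotonation of the enone occurs at the alpha' carbon C17, and palladation of the silyl dienol ether followed by beta-hydride elimination introduces C17=C18, the enone arm that later accepts the aryl anion.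

Step 6
Reactants: 8 (4aS,5S)-4a-allyl-5-(tert-butyldimethylsilyloxy)-5,6,7,8-tetrahydronaphthalen-2(4aH)-one
Product: 9 (4aS,5S)-4a-allyl-5-(tert-butyldimethylsilyloxy)-4a,5,6,7-tetrahydronaphthalene-2,8-dione
Conditions: Rh2(caprolactamate)4 (1 mol%), t-BuOOH (70% in water), K2CO3, CH2Cl2, rt
Reagents that add atoms: tert-butyl hydroperoxide CC(C)(C)OO
Why: Dirhodium-catalysed allylic oxidation with tert-butyl hydroperoxide, the known conversion of an enone into an ene-dione. The C11 methylene is the only ring position that is allylic and gamma to the dienone carbonyl, so hydrogen abstraction and collapse of the mixed peroxide should place the ketone there.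

Step 7
Reactants: 9 (4aS,5S)-4a-allyl-5-(tert-butyldimethylsilyloxy)-4a,5,6,7-tetrahydronaphthalene-2,8-dione
Product: 10 (4aS,5S)-4a-allyl-5-(tert-butyldimethylsilyloxy)-8-(dimethylphenylsilyloxy)-4a,5,6,7-tetrahydronaphthalen-2(1H)-one
Conditions: [(Ph3P)CuH]6 (5 mol%), PhMe2SiH (1.1 equiv), toluene, rt
Reagents that add atoms: dimethylphenylsilane C[SiH](C)c1ccccc1
Why: Copper hydride-catalysed 1,4-hydrosilylation of an enone. Hydride should add to C14, the unhindered beta carbon of the s-cis C11 enone and the doubly activated carbon of the ene-dione, and the copper enolate is silylated by the silane. The C11–C13 silyl enol ether is thus formed without any deprotonation, which would instead remove the more acidic C14 hydrogens.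

Step 8
Reactants: 11 2,5-dimethoxyphenol
Product: 12 2,5-dimethoxyphenyl N-isopropylcarbamate
Conditions: i-PrNCO, Et3N (cat.), CH2Cl2, rt
Reagents that add atoms: isopropyl isocyanate CC(C)N=C=O
Why: Addition of the phenol to the isocyanate gives a carbamate that serves as a directing group for ortho-metalation and can be removed under mild conditions.

Step 9
Reactants: 12 2,5-dimethoxyphenyl N-isopropylcarbamate
Product: 15 3,6-dimethoxy-2-(trimethylsilyl)phenyl N-isopropylcarbamate, via N-silyl carbamate 13 (not isolated), via N-silyl aryl silane 14 (not isolated)
Conditions: t-BuMe2SiOTf, Me2NCH2CH2NMe2, Et2O, 0 °C to rt; n-BuLi, −78 °C; Me3SiCl; aq. NaHSO4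
Reagents that add atoms: chlorotrimethylsilane C[Si](C)(C)Cl
Why: Directed ortho-metalation. After temporary N-silylation the only hydrogen ortho to the carbamate, which is also ortho to a methoxy group, is lithiated and silylated. The N–Si bond is cleaved in the acidic work-up.

Step 10
Reactants: 15 3,6-dimethoxy-2-(trimethylsilyl)phenyl N-isopropylcarbamate
Product: 17 3,6-dimethoxy-2-(trimethylsilyl)phenyl trifluoromethanesulfonate, via 3,6-dimethoxy-2-(trimethylsilyl)phenol 16 (not isolated)
Conditions: Et2NH, DBU, MeCN, 40 °C; then PhNTf2, rt
Reagents that add atoms: N-phenylbis(trifluoromethanesulfonimide) O=S(=O)(N(c1ccccc1)S(=O)(=O)C(F)(F)F)C(F)(F)F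
Why: Base-induced loss of isopropyl isocyanate, which is captured by diethylamine as a urea, frees the phenoxide. Triflation in the same flask gives the ortho-silyl aryl triflate without exposing the aryl–silicon bond to acid.

Step 11
Reactants: 10 (4aS,5S)-4a-allyl-5-(tert-butyldimethylsilyloxy)-8-(dimethylphenylsilyloxy)-4a,5,6,7-tetrahydronaphthalen-2(1H)-one; 17 3,6-dimethoxy-2-(trimethylsilyl)phenyl trifluoromethanesulfonate
Product: 21 C15 enol triflate of the C6-allyl C7-silyloxy tetracycle, via cesium C11 enolate 18 (not isolated), via 3,6-dimethoxybenzyne 19 (not isolated), via cesium C15 enolate 20 (not isolated)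
Conditions: CsF (4 equiv), 18-crown-6, THF, 0 °C to rt, slow addition of 10 to 17 (1.5 equiv); then PhNTf2, −20 °C to rt
Reagents that add atoms: N-phenylbis(trifluoromethanesulfonimide) O=S(=O)(N(c1ccccc1)S(=O)(=O)C(F)(F)F)C(F)(F)F
Why: Fluoride cleaves the silyl enol ether to enolate 18 and, in parallel, triggers 1,2-elimination of 17 to aryne 19. The tetrasubstituted enolate carbon C13 adds to the aryne (C13–C26), and the ortho aryl anion at C19 closes ring D by 5-exo-trig conjugate addition to C18 of the ring C enone (C18–C19), leaving the C15 enolate 20, which is O-triflated before it can equilibrate. The closest known reaction type is the insertion of an aryne by a carbon nucleophile with intramolecular Michael capture of the aryl anion (indane-forming aryne annulation), followed by ordinary enolate triflation. C13 is set by C6: the allyl group is pseudoaxial and eclipses the approach on its own face, while the opposite face of the flattened ring C has no syn-axial hydrogens and meets only the axial hydrogen of C7, the silyloxy group being equatorial. C18 is then fixed, because the two-atom tether allows only cis closure across C13–C6–C18. The aryne is symmetric, so the arene has no regiochemistry. The aryl anion should prefer C18 because C7 is masked as a silyl ether, which removes the only other five-membered closure, and because attack on the C11 carbonyl would form a four-membered ring. Slow addition keeps the free enolate dilute, so that proton transfer to the C14 position and a second arylation of 20 are suppressed.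

Step 12
Reactants: 21 C15 enol triflate of the C6-allyl C7-silyloxy tetracycle
Product: 22 C15-methyl tetracycle with C7 silyl ether and C11 ketone
Conditions: Me2Zn, Pd(PPh3)4 (5 mol%), THF, 0 °C to rt
Reagents that add atoms: dimethylzinc C[Zn]C
Why: Negishi coupling of the enol triflate installs C16 on the C15=C17 alkene, whose position is fixed by the triflate. The hindered C11 ketone and the terminal alkene should not react with the organozinc.

Step 13
Reactants: 22 C15-methyl tetracycle with C7 silyl ether and C11 ketone
Product: 23 C7 alcohol of the C15-methyl tetracycle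
Conditions: Bu4NF, THF, rt
Reagents that add atoms: none
Why: Fluoride-mediated cleavage of the silyl ether. C13 is quaternary and C18 is a bridgehead, so the basic medium cannot epimerise any centre.

Step 14
Reactants: 23 C7 alcohol of the C15-methyl tetracycle
Product: 24 C7,C11-diketone of the C15-methyl tetracycle
Conditions: Dess–Martin periodinane, NaHCO3, CH2Cl2, rt
Reagents that add atoms: none
Why: Mild oxidation of the secondary alcohol restores the C7 carbonyl. C7 becomes planar before ring A is closed, so nothing on the one-carbon bridge shields the exo side of C4.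

Step 15
Reactants: 24 C7,C11-diketone of the C15-methyl tetracycle
Product: 26 ring B ene-dione (C9=C10) of the C15-methyl tetracycle, via bis(trimethylsilyl) dienol ether 25 (not isolated)
Conditions: Me3SiOTf, Et3N, CH2Cl2, 0 °C; then Pd(OAc)2, MeCN, rt
Reagents that add atoms: none
Why: Soft enolisation can only occur towards C9 and C10 because C6 and C13 are quaternary, giving the 1,4-bis(silyloxy)-1,3-diene. Saegusa–Ito-type oxidation of this diene gives the ene-dione with no regiochemical choice.

Step 16
Reactants: 26 ring B ene-dione (C9=C10) of the C15-methyl tetracycle; 27 (2-methylallyl)trimethylsilane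
Product: 28 allylsilane with C6-[(E)-3-methyl-4-(trimethylsilyl)but-2-enyl] side chain
Conditions: 27 (10 equiv), (H2IMes)(PCy3)Cl2Ru=CHPh (second-generation Grubbs catalyst, 10 mol%), CH2Cl2, 40 °C
Reagents that add atoms: none
Why: Olefin cross-metathesis between the terminal allyl group and the 1,1-disubstituted alkene of 27 (used in excess). The trisubstituted ring alkene and the cyclic ene-dione should not take part, and either alkene geometry of the product can be used.

Step 17
Reactants: 28 allylsilane with C6-[(E)-3-methyl-4-(trimethylsilyl)but-2-enyl] side chain
Product: 29 dimethyl ether of the target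
Conditions: TiCl4, CH2Cl2, −78 °C; aq. NaHCO3
Reagents that add atoms: none
Why: Intramolecular Hosomi–Sakurai conjugate addition. The gamma carbon C4 attacks C9 of the Lewis acid-activated ene-dione (5-exo-trig) and loss of the silyl group from the beta-silyl cation forms the isopropenyl group. C9 is fixed by the bridge, and C4 should form with the side chain anti to C10 (antiperiplanar alkenes), because this places it next to the planar C7 carbonyl and away from the metal-bound enolate, and no hydrogen has to be delivered to C10. Attack at C9 over C10 should be favoured by five-membered ring formation and by coordination of titanium to O11, which the neighbouring C24 methoxy group can assist.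

Step 18
Reactants: 29 dimethyl ether of the target
Product: 31 target hydroquinone CNP0287617.1, via quinone 30 (not isolated)
Conditions: (NH4)2Ce(NO3)6, MeCN/H2O, 0 °C; then aq. Na2S2O4, EtOAc, rt
Reagents that add atoms: water O
Why: Oxidative demethylation of the 1,4-dimethoxyarene gives the quinone, with water supplying the oxygen atoms. The quinone cannot tautomerise to a quinone methide because C18 is a bridgehead, and dithionite in the work-up reduces it to the hydroquinone without touching ketones or alkenes.

## Compound list

1 | 2-allylcyclohexane-1,3-dione | C=CCC1C(=O)CCCC1=O | starting material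
2 | methyl vinyl ketone (but-3-en-2-one) | C=CC(C)=O | starting material
3 | 2-allyl-2-(3-oxobutyl)cyclohexane-1,3-dione | C=CCC1(CCC(C)=O)C(=O)CCCC1=O | intermediate
4 | (R)-8a-allyl-3,4,8,8a-tetrahydronaphthalene-1,6(2H,7H)-dione | C=CC[C@@]12C(=O)CCCC1=CC(=O)CC2 | intermediate
5 | (4aR,5S)-4a-allyl-5-hydroxy-4,4a,5,6,7,8-hexahydronaphthalen-2(3H)-one (C7 hydroxyl cis to allyl) | C=CC[C@@]12[C@@H](O)CCCC1=CC(=O)CC2 | intermediate
6 | (4aR,5S)-4a-allyl-5-(tert-butyldimethylsilyloxy)-4,4a,5,6,7,8-hexahydronaphthalen-2(3H)-one | C=CC[C@@]12[C@@H](O[Si](C)(C)C(C)(C)C)CCCC1=CC(=O)CC2 | intermediate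
7 | cross-conjugated trimethylsilyl dienol ether of 6 (C15 silyloxy, C15=C17 and C13=C14) | C=CC[C@@]12[C@@H](O[Si](C)(C)C(C)(C)C)CCCC1=CC(O[Si](C)(C)C)=CC2 | intermediate
8 | (4aS,5S)-4a-allyl-5-(tert-butyldimethylsilyloxy)-5,6,7,8-tetrahydronaphthalen-2(4aH)-one | C=CC[C@@]12[C@@H](O[Si](C)(C)C(C)(C)C)CCCC1=CC(=O)C=C2 | intermediate
9 | (4aS,5S)-4a-allyl-5-(tert-butyldimethylsilyloxy)-4a,5,6,7-tetrahydronaphthalene-2,8-dione | C=CC[C@@]12[C@@H](O[Si](C)(C)C(C)(C)C)CCC(=O)C1=CC(=O)C=C2 | intermediate
10 | (4aS,5S)-4a-allyl-5-(tert-butyldimethylsilyloxy)-8-(dimethylphenylsilyloxy)-4a,5,6,7-tetrahydronaphthalen-2(1H)-one | C=CC[C@@]12[C@@H](O[Si](C)(C)C(C)(C)C)CCC(O[Si](C)(C)c3ccccc3)=C1CC(=O)C=C2 | intermediate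
11 | 2,5-dimethoxyphenol | COc1ccc(OC)c(O)c1 | starting material
12 | 2,5-dimethoxyphenyl N-isopropylcarbamate | COc1ccc(OC)c(OC(=O)NC(C)C)c1 | intermediate
13 | 2,5-dimethoxyphenyl N-(tert-butyldimethylsilyl)-N-isopropylcarbamate | COc1ccc(OC)c(OC(=O)N(C(C)C)[Si](C)(C)C(C)(C)C)c1 | intermediate
14 | 3,6-dimethoxy-2-(trimethylsilyl)phenyl N-(tert-butyldimethylsilyl)-N-isopropylcarbamate | COc1ccc(OC)c(OC(=O)N(C(C)C)[Si](C)(C)C(C)(C)C)c1[Si](C)(C)C | intermediate
15 | 3,6-dimethoxy-2-(trimethylsilyl)phenyl N-isopropylcarbamate | COc1ccc(OC)c(OC(=O)NC(C)C)c1[Si](C)(C)C | intermediate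
16 | 3,6-dimethoxy-2-(trimethylsilyl)phenol (present as its amidinium phenoxide) | COc1ccc(OC)c(O)c1[Si](C)(C)C | intermediate
17 | 3,6-dimethoxy-2-(trimethylsilyl)phenyl trifluoromethanesulfonate | COc1ccc(OC)c(OS(=O)(=O)C(F)(F)F)c1[Si](C)(C)C | intermediate
18 | cesium C11 enolate of the bicyclic enone (C11=C13, C6 allyl, C7 silyl ether) | C=CC[C@@]12[C@@H](O[Si](C)(C)C(C)(C)C)CCC([O-])=C1CC(=O)C=C2.[Cs+] | intermediate
19 | 3,6-dimethoxybenzyne | COC1=CC=C(OC)C#C1 | intermediate
20 | cesium C15 enolate of the tetracycle (C15=C17; arene bridge anti to allyl; H18 trans to the C13–aryl bond) | C=CC[C@@]23[C@@H](O[Si](C)(C)C(C)(C)C)CCC(=O)[C@@]21CC([O-])=C[C@@H]3c2c(OC)ccc(OC)c21.[Cs+] | intermediate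
21 | tetracyclic C15 enol triflate (C6 allyl, C7 tert-butyldimethylsilyl ether cis to allyl, C11 ketone, 20,24-dimethoxyarene bridging C13 and C18 anti to allyl) | C=CC[C@@]23[C@@H](O[Si](C)(C)C(C)(C)C)CCC(=O)[C@@]21CC(OS(=O)(=O)C(F)(F)F)=C[C@@H]3c2c(OC)ccc(OC)c21 | intermediate
22 | C15-methyl tetracycle (C15=C17 alkene, C7 silyl ether, C11 ketone) | C=CC[C@@]23[C@@H](O[Si](C)(C)C(C)(C)C)CCC(=O)[C@@]21CC(C)=C[C@@H]3c2c(OC)ccc(OC)c21 | intermediate
23 | C7 alcohol of the C15-methyl tetracycle | C=CC[C@@]23[C@@H](O)CCC(=O)[C@@]21CC(C)=C[C@@H]3c2c(OC)ccc(OC)c21 | intermediate
24 | C7,C11-diketone of the C15-methyl tetracycle | C=CC[C@@]23C(=O)CCC(=O)[C@@]21CC(C)=C[C@@H]3c2c(OC)ccc(OC)c21 | intermediate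
25 | C7,C11-bis(trimethylsilyloxy) ring B 1,3-diene | C=CC[C@@]23C(O[Si](C)(C)C)=CC=C(O[Si](C)(C)C)[C@@]21CC(C)=C[C@@H]3c2c(OC)ccc(OC)c21 | intermediate
26 | ring B ene-dione (C7 and C11 ketones, C9=C10) with C6 allyl | C=CC[C@@]23C(=O)C=CC(=O)[C@@]21CC(C)=C[C@@H]3c2c(OC)ccc(OC)c21 | intermediate
27 | (2-methylallyl)trimethylsilane | C=C(C)C[Si](C)(C)C | starting material
28 | ene-dione with C6-[(E)-3-methyl-4-(trimethylsilyl)but-2-enyl] side chain (E isomer shown; the Z isomer converges) | C[Si](C)(C)C/C(C)=C/C[C@@]23C(=O)C=CC(=O)[C@@]21CC(C)=C[C@@H]3c2c(OC)ccc(OC)c21 | intermediate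
29 | dimethyl ether of the target (ring A closed, isopropenyl at C4 exo) | C=C(C)[C@H]1C[C@@]23C(=O)[C@@H]1CC(=O)[C@@]21CC(C)=C[C@@H]3c2c(OC)ccc(OC)c21 | intermediate
30 | quinone of the target | C=C(C)[C@H]1C[C@@]23C(=O)[C@@H]1CC(=O)[C@@]21CC(C)=C[C@@H]3C2=C1C(=O)C=CC2=O | intermediate
31 | CNP0287617.1 (hydroquinone) | C=C(C)[C@H]1C[C@@]23C(=O)[C@@H]1CC(=O)[C@@]21CC(C)=C[C@@H]3c2c(O)ccc(O)c21 | target

## Step count and weak points

Total: 18 steps. Longest linear sequence: 15 steps (steps 1–7 and 11–18). The aryne precursor branch (steps 8–10) joins at step 11.

**Step 11 (key step).** Several processes can compete: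
- proton transfer that converts the C11 enolate into the more stable C14 dienolate before the aryne arrives;
- capture of the aryl anion by a proton or by the C11 carbonyl (four-membered closure and ring expansion) instead of C18;
- loss of facial selectivity at C13;
- a second arylation of enolate 20;
- incomplete O-triflation.

Fallback: the two bonds are made in two polar steps, starting from 10 and rejoining at 22.
- Copper-catalysed conjugate addition (CuBr·SMe2) of (2-bromo-3,6-dimethoxyphenyl)magnesium chloride F1 to C18 of 10, anti to the allyl group. F1 is prepared from 2,3-dibromo-1,4-dimethoxybenzene and iPrMgCl·LiCl.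
- Trapping of the magnesium enolate with N-(5-chloropyridin-2-yl)bis(trifluoromethanesulfonimide) gives the C18-aryl C15 enol triflate F2, which still carries the C11 silyl enol ether.
- Negishi methylation as in step 12 gives the C15-methyl aryl bromide F3.
- Fluoride-promoted, palladium-catalysed intramolecular alpha-arylation of the silyl enol ether (Pd2(dba)3, P(t-Bu)3, CsF) closes C13–C26 as a five-membered ring and gives 22.

The hindered quaternary carbon is then formed intramolecularly. The cost is a conjugate addition with a di-ortho-substituted aryl nucleophile.

**Step 7.** Hydride may be delivered to C18 (the other enone arm), a second reduction may follow, or the silyl enol ether may hydrolyse during isolation.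

Fallback: reduction is replaced by isomerisation, starting from 9 and rejoining at 10.
- Luche reduction (NaBH4, CeCl3·7H2O, MeOH, −78 °C) of the more electrophilic C11 carbonyl gives the C11-hydroxy dienone F5.
- Silylation with PhMe2SiCl and imidazole gives the C11-silyloxy dienone F6.
- Deprotonation with KN(SiMe3)2 at −78 °C, where the C11 hydrogen is the only acidic one, followed by kinetic protonation of the extended enolate at the alpha carbon C14 with acetic acid, moves the alkene out of conjugation and gives 10.

**Step 6.** The peroxy radical may abstract the allylic hydrogens of the C6 allyl group or add to the terminal alkene, and over-oxidation is possible.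

Fallback: halogenation and substitution-oxidation, starting from 8 and rejoining at 9.
- Radical bromination with N-bromosuccinimide under visible light in PhCF3 at rt gives the C11-bromo dienone F4.
- Oxidation of the allylic bromide with N-methylmorpholine N-oxide in MeCN gives 9.

**Step 17.** C4 may attack C10 (beta to the C7 carbonyl) and give the bicyclo[2.2.2] isomer. The synclinal arrangement may give the C4 epimer. The allylsilane may be protodesilylated before it cyclises.

Fallback: the polarity is reversed, starting from 24 and rejoining at 29.
- Cross-metathesis of 24 with 2-methylallyl acetate under the same ruthenium carbene gives the (E)-allylic acetate F7.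
- Pd(PPh3)4 and NaH in THF then effect an intramolecular Tsuji–Trost alkylation. The C7 enolate attacks the near terminus C4 of the allylpalladium unit through C9, closing the five-membered ring and forming the isopropenyl group.

Ring B stays saturated in this fallback, so C10 could only react as the C11 enolate and would have to form the more strained bridged ring.

## Further compounds

F1 | step 11 | (2-bromo-3,6-dimethoxyphenyl)magnesium chloride | COc1ccc(OC)c([Mg]Cl)c1Br
F2 | step 11 | C18-(2-bromo-3,6-dimethoxyphenyl) C15 enol triflate retaining the C11 dimethylphenylsilyl enol ether | C=CC[C@@]12[C@@H](O[Si](C)(C)C(C)(C)C)CCC(O[Si](C)(C)c3ccccc3)=C1CC(OS(=O)(=O)C(F)(F)F)=C[C@@H]2c1c(OC)ccc(OC)c1Br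
F3 | step 11 | C15-methyl C18-(2-bromo-3,6-dimethoxyphenyl) C11 silyl enol ether | C=CC[C@@]12[C@@H](O[Si](C)(C)C(C)(C)C)CCC(O[Si](C)(C)c3ccccc3)=C1CC(C)=C[C@@H]2c1c(OC)ccc(OC)c1Br
F4 | step 6 | C11-bromo dienone (mixture at C11) | C=CC[C@@]12[C@@H](O[Si](C)(C)C(C)(C)C)CCC(Br)C1=CC(=O)C=C2
F5 | step 7 | C11-hydroxy dienone (mixture at C11) | C=CC[C@@]12[C@@H](O[Si](C)(C)C(C)(C)C)CCC(O)C1=CC(=O)C=C2
F6 | step 7 | C11-(dimethylphenylsilyloxy) dienone | C=CC[C@@]12[C@@H](O[Si](C)(C)C(C)(C)C)CCC(O[Si](C)(C)c3ccccc3)C1=CC(=O)C=C2
F7 | step 17 | (E)-allylic acetate of diketone 24 | CC(=O)OC/C(C)=C/C[C@@]23C(=O)CCC(=O)[C@@]21CC(C)=C[C@@H]3c2c(OC)ccc(OC)c21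
A1 | alternative 1 | bis(alkynyl pinacol boronate) of the ring A–C tricycle | C=C(C)[C@H]1C[C@@]23C(=O)[C@@H]1CC(=O)[C@@]2(C#CB4OC(C)(C)C(C)(C)O4)CC(C)=C[C@@H]3C#CB5OC(C)(C)C(C)(C)O5
A2 | alternative 1 | ethyne | C#C
A3 | alternative 1 | aryl bis(pinacol boronate) of the complete skeleton | C=C(C)[C@H]1C[C@@]23C(=O)[C@@H]1CC(=O)[C@@]21CC(C)=C[C@@H]3c2c(B4OC(C)(C)C(C)(C)O4)ccc(B5OC(C)(C)C(C)(C)O5)c21
A4 | alternative 2 | mirror-symmetric 4,5-dihydroxy-1,8-dimethoxyfluorene with C9 allylic methyl carbonate side chain | COc1ccc(O)c2c1C(C=C(C)COC(=O)OC)c1c(OC)ccc(O)c12
A5 | alternative 2 | bridged tetracyclic dienone with C7 methyl enol ether | O=C1C=CC(OC)=C2[C@@H]3C=C(C)C[C@]12c1c(O)ccc(OC)c13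
A6 | alternative 3 | benzocycloheptene C13 chloride with triethylsilyl enol ether and tethered 3-acetyl-5,5-dimethoxycyclopentadiene (C13 and C18 not defined) | C=C(O[Si](CC)(CC)CC)C1(Cl)CC(C)=CC(C2=CC(C(C)=O)=CC2(OC)OC)c2c(OC)ccc(OC)c12
A7 | alternative 3 | pentacyclic C4-acetyl enone with C7 dimethyl ketal | CC(=O)C1=C[C@@]23C(OC)(OC)[C@@H]1CC(=O)[C@@]21CC(C)=C[C@@H]3c2c(OC)ccc(OC)c21
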